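**Retrosynthetic overview**
1. Target 16 ⇐ 15: one BCl3 operation removes the 2'- and 4'-O-benzyl groups and the 5-O-methyl group that is chelated to the C4 carbonyl.
2. 15 ⇐ 13 (key): ring C (O1, C2, C3–OH, C4=O, C4a, C8a) is the ring-expanded form of the furanone ring of a (Z)-aurone, in which O1 sits on the carbon that becomes C3 and the benzylidene carbon becomes C2. Bromine addition, hydroxide opening and re-closure form the O1–C2 bond.
3. 13 ⇐ 6 + 12: aldol condensation forms the exocyclic C=C bond.
4. 6 ⇐ 2 + 3 ⇐ 1: Friedel–Crafts chloroacetylation of 1,2,3,5-tetramethoxybenzene with loss of the buttressed ortho methyl ether, then 5-exo-tet O-alkylation.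
5. 12 ⇐ 7: benzylation, Baeyer–Villiger oxidation, O-methylation, Vilsmeier–Haack formylation. Rings A and B are bought as benzenes, the furanone ring is closed in step 3, and ring C is formed last from it in step 9.

Key step: step 9

Remark: the target has no stereocentre; flavonol 15 holds one oxygen atom more than aurone 13, so the ring expansion is an oxidation in which bromine is the oxidant and hydroxide supplies the C3 oxygen.

**Route**

Step 1
Reactants: 1 3,4,5-trimethoxyphenol
Product: 2 1,2,3,5-tetramethoxybenzene
Conditions: MeI, K2CO3, acetone, reflux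
Reagents that add atoms: iodomethane CI
Why: Williamson O-methylation of the only phenol should give the symmetric arene whose two free ring positions are equivalent.

Step 2
Reactants: 2 1,2,3,5-tetramethoxybenzene; 3 chloroacetyl chloride
Product: 5 2-chloro-1-(2-hydroxy-3,4,6-trimethoxyphenyl)ethan-1-one, via tetramethoxyphenyl chloromethyl ketone 4 (not isolated)
Conditions: AlCl3 (2.5 equiv), CH2Cl2, 0 °C → rt; aq. HCl
Reagents that add atoms: none
Why: Friedel–Crafts acylation can only occur at the two equivalent free positions, and AlCl3 should then cleave by chelation the ortho methyl ether that is buttressed between the acyl group and the neighbouring methoxy group (twisted out of the ring plane, hence the more basic oxygen), the selective ortho-demethylation known for this arene with acetyl chloride.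

Step 3
Reactants: 5 2-chloro-1-(2-hydroxy-3,4,6-trimethoxyphenyl)ethan-1-one
Product: 6 4,6,7-trimethoxybenzofuran-3(2H)-one
Conditions: NaOAc, EtOH, reflux
Reagents that add atoms: none
Why: Intramolecular Williamson etherification (5-exo-tet) of the phenoxide on the α-chloro ketone should close the furanone under a base too weak to cause aldol self-condensation.

Step 4
Reactants: 7 2,4-dihydroxybenzaldehyde
Product: 8 2,4-bis(benzyloxy)benzaldehyde
Conditions: BnBr (2.5 equiv), K2CO3, DMF, 70 °C
Reagents that add atoms: benzyl bromide BrCc1ccccc1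
Why: Williamson benzylation should take both phenols, heating being needed for the 2-hydroxyl that is hydrogen-bonded to the aldehyde.

Step 5
Reactants: 8 2,4-bis(benzyloxy)benzaldehyde
Product: 10 2,4-bis(benzyloxy)phenol, via aryl formate 9 (not isolated)
Conditions: mCPBA, CH2Cl2, 0 °C → rt; aq. NaHCO3 wash; then K2CO3 (cat.), MeOH, rt
Reagents that add atoms: 3-chloroperoxybenzoic acid OOC(=O)c1cccc(Cl)c1
Why: Baeyer–Villiger oxidation of the aldehyde with migration of the electron-rich aryl group should give the formate, which is methanolysed to the phenol.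

Step 6
Reactants: 10 2,4-bis(benzyloxy)phenol
Product: 11 2,4-bis(benzyloxy)-1-methoxybenzene
Conditions: MeI, K2CO3, DMF, rt
Reagents that add atoms: iodomethane CI
Why: Williamson O-methylation of the free phenol, which is prone to air oxidation and is therefore capped at once.

Step 7
Reactants: 11 2,4-bis(benzyloxy)-1-methoxybenzene
Product: 12 2,4-bis(benzyloxy)-5-methoxybenzaldehyde
Conditions: POCl3, DMF, 0 → 70 °C; then aq. NaOAc
Reagents that add atoms: N,N-dimethylformamide CN(C)C=O; water O
Why: Vilsmeier–Haack formylation should go to the position ortho to one benzyloxy group and para to the other, the only site activated by two alkoxy groups that is not flanked by both of them.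

Step 8
Reactants: 6 4,6,7-trimethoxybenzofuran-3(2H)-one; 12 2,4-bis(benzyloxy)-5-methoxybenzaldehyde
Product: 13 (Z)-2-[2,4-bis(benzyloxy)-5-methoxybenzylidene]-4,6,7-trimethoxybenzofuran-3(2H)-one
Conditions: Al2O3 (neutral, activated), CH2Cl2, rt
Reagents that add atoms: none
Why: Aldol condensation of the acidic C2 methylene with the aldehyde followed by dehydration should give the thermodynamically preferred (Z)-alkene, in which the aryl group is syn to O1 and away from the C3 carbonyl.

Step 9
Reactants: 13 (Z)-2-[2,4-bis(benzyloxy)-5-methoxybenzylidene]-4,6,7-trimethoxybenzofuran-3(2H)-one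
Product: 15 2-[2,4-bis(benzyloxy)-5-methoxyphenyl]-3-hydroxy-5,7,8-trimethoxy-4H-chromen-4-one, via aurone dibromide 14 (not isolated)
Conditions: pyridinium tribromide (1.0 equiv), CH2Cl2, −20 → 0 °C; evaporate cold; 2 M aq. KOH, THF, 0 °C → rt, N2; then 1 M HCl
Reagents that add atoms: potassium hydroxide [K+].[OH-]
Why: Pyridinium tribromide should deliver one equivalent of bromine across the exocyclic C2=CH bond (bromonium character at C2, bromide to the benzylic carbon whose cation the 2,4-dialkoxyaryl group stabilises) to give dibromide 14. Hydroxide then replaces the bromide on the ketal-like C2, the hemiketal opens to a ring A phenoxide and a 1,2-diketone, and the phenoxide O1 displaces the benzylic bromide in a 6-exo-tet closure that forms the O1–C2 bond of ring C; enolisation of the chroman-3,4-dione gives the 3-hydroxy-4-pyranone. This is the Auwers flavonol synthesis, the ring expansion of an aurone dibromide by alkali. No stereocentre remains, since both sp3 centres of racemic 14 return to sp2 carbons, so its diastereomeric composition is of no consequence. The step needs bromine to add to the alkene and not to substitute C5 of the benzofuranone (the later C6 of ring A) or C3' of ring B; one equivalent of the mild solid tribromide at low temperature, the activation of the alkene by O1 and the ring B donors, and the deactivation of ring A by its vinylogous-ester carbonyl should secure this. Alcohol-free aqueous KOH in THF is chosen so that the labile benzylic bromide meets no alkoxide before the phenoxide is set free.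

Step 10
Reactants: 15 2-[2,4-bis(benzyloxy)-5-methoxyphenyl]-3-hydroxy-5,7,8-trimethoxy-4H-chromen-4-one
Product: 16 2-(2,4-dihydroxy-5-methoxyphenyl)-3,5-dihydroxy-7,8-dimethoxy-4H-chromen-4-one (CNP0319239.0)
Conditions: BCl3 (1 M in CH2Cl2, 8 equiv), C6HMe5 (6 equiv), CH2Cl2, −78 → 0 °C, then rt; MeOH, aq. HCl
Reagents that add atoms: none
Why: BCl3 should cleave the two aryl benzyl ethers at low temperature while pentamethylbenzene traps the benzyl cations (Friedel–Crafts scavenging), and on warming remove only the methyl ether peri to the C4 carbonyl through a six-membered boron chelate, leaving the unchelated 7-, 8- and 5'-methyl ethers.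

**Compound list**
1 | 3,4,5-trimethoxyphenol | COc1cc(O)cc(OC)c1OC | starting material
2 | 1,2,3,5-tetramethoxybenzene | COc1cc(OC)c(OC)c(OC)c1 | intermediate
3 | chloroacetyl chloride | O=C(Cl)CCl | starting material
4 | 2-chloro-1-(2,3,4,6-tetramethoxyphenyl)ethan-1-one (formed in the flask, not isolated) | COc1cc(OC)c(C(=O)CCl)c(OC)c1OC | intermediate
5 | 2-chloro-1-(2-hydroxy-3,4,6-trimethoxyphenyl)ethan-1-one | COc1cc(OC)c(C(=O)CCl)c(O)c1OC | intermediate
6 | 4,6,7-trimethoxybenzofuran-3(2H)-one | COc1cc(OC)c2c(c1OC)OCC2=O | intermediate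
7 | 2,4-dihydroxybenzaldehyde | O=Cc1ccc(O)cc1O | starting material
8 | 2,4-bis(benzyloxy)benzaldehyde | O=Cc1ccc(OCc2ccccc2)cc1OCc1ccccc1 | intermediate
9 | 2,4-bis(benzyloxy)phenyl formate (formed in the flask, not isolated) | O=COc1ccc(OCc2ccccc2)cc1OCc1ccccc1 | intermediate
10 | 2,4-bis(benzyloxy)phenol | Oc1ccc(OCc2ccccc2)cc1OCc1ccccc1 | intermediate
11 | 2,4-bis(benzyloxy)-1-methoxybenzene | COc1ccc(OCc2ccccc2)cc1OCc1ccccc1 | intermediate
12 | 2,4-bis(benzyloxy)-5-methoxybenzaldehyde | COc1cc(C=O)c(OCc2ccccc2)cc1OCc1ccccc1 | intermediate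
13 | (Z)-2-[2,4-bis(benzyloxy)-5-methoxybenzylidene]-4,6,7-trimethoxybenzofuran-3(2H)-one | COc1cc(/C=C2\Oc3c(OC)c(OC)cc(OC)c3C2=O)c(OCc2ccccc2)cc1OCc1ccccc1 | intermediate
14 | rac-(2R)-2-bromo-2-{(S)-bromo[2,4-bis(benzyloxy)-5-methoxyphenyl]methyl}-4,6,7-trimethoxybenzofuran-3(2H)-one (anti adduct, one enantiomer drawn; formed in the flask, not isolated) | COc1cc([C@H](Br)[C@@]2(Br)Oc3c(OC)c(OC)cc(OC)c3C2=O)c(OCc2ccccc2)cc1OCc1ccccc1 | intermediate
15 | 2-[2,4-bis(benzyloxy)-5-methoxyphenyl]-3-hydroxy-5,7,8-trimethoxy-4H-chromen-4-one | COc1cc(-c2oc3c(OC)c(OC)cc(OC)c3c(=O)c2O)c(OCc2ccccc2)cc1OCc1ccccc1 | intermediate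
16 | 2-(2,4-dihydroxy-5-methoxyphenyl)-3,5-dihydroxy-7,8-dimethoxy-4H-chromen-4-one | COc1cc(-c2oc3c(OC)c(OC)cc(O)c3c(=O)c2O)c(O)cc1O | target

**Step count and risk**

Total step count: 10. Longest linear sequence: 7 steps (steps 4 to 10, from 7).

Steps most likely to fail:

1. Step 9. After bromine addition the base may take HBr out of 14, or hydrolyse its benzylic C–Br bond, before the furanone opens, so that an aurone-type product is returned and the ring does not expand. The 4- and 6-methoxy donors make C2 and C3 less electrophilic and favour this diversion, and nuclear bromination would use up the single equivalent of reagent. The fallback sets out from 2 and 12 and comes back at 15. Friedel–Crafts acetylation of 2 (acetyl chloride, AlCl3, Et2O) would give 1-(2,3,4,6-tetramethoxyphenyl)ethan-1-one F1, which loses its buttressed ortho methyl group in the same flask to give 1-(2-hydroxy-3,4,6-trimethoxyphenyl)ethan-1-one F2. Claisen–Schmidt condensation of this ketone with 12 (KOH, EtOH, rt) would give (E)-3-[2,4-bis(benzyloxy)-5-methoxyphenyl]-1-(2-hydroxy-3,4,6-trimethoxyphenyl)prop-2-en-1-one F3. Catalytic I2 in DMSO at 120 °C would close and dehydrogenate the chalcone to 2-[2,4-bis(benzyloxy)-5-methoxyphenyl]-5,7,8-trimethoxy-4H-chromen-4-one F4. DMDO in acetone/CH2Cl2 at 0 °C would epoxidise C2=C3 to racemic 2-[2,4-bis(benzyloxy)-5-methoxyphenyl]-2,3-epoxy-5,7,8-trimethoxychroman-4-one F5, which a trace of TsOH opens and tautomerises to 15.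

2. Step 10. Benzyl cations set free by BCl3 may attack the electron-rich rings if trapping is too slow, and the chelation-driven ether cleavage may run on from the 5-O-methyl group to the 7-, 8- or 5'-O-methyl groups while the last benzyl ether is still being removed. The fallback sets out from 15 and comes back at 16. Hydrogenolysis (H2, Pd/C, EtOAc–MeOH, rt) would remove both benzyl groups without any cation and give 2-(2,4-dihydroxy-5-methoxyphenyl)-3-hydroxy-5,7,8-trimethoxy-4H-chromen-4-one F6. Anhydrous AlCl3 in MeCN at rt would then cleave only the methyl ether peri to the carbonyl and give 16.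

3. Step 2. Under excess AlCl3 the ether cleavage that follows the acylation may not be confined to the buttressed 2-methoxy group, or may go on to a second methyl ether, and the chloromethyl ketone may alkylate unreacted arene. The fallback sets out from 2 and comes back at 6; the halogen is brought in only after the Lewis acid step. Acetylation of 2 (acetyl chloride, AlCl3, Et2O, 0 °C → rt), the acyl chloride for which the selective ortho-demethylation of this arene is established, would give 1-(2,3,4,6-tetramethoxyphenyl)ethan-1-one F7 and from it, in the same flask, 1-(2-hydroxy-3,4,6-trimethoxyphenyl)ethan-1-one F8. Bromination at the methyl group with CuBr2 in EtOAc–CHCl3 at reflux would give 2-bromo-1-(2-hydroxy-3,4,6-trimethoxyphenyl)ethan-1-one F9, and NaOAc in EtOH at reflux would close it to 6.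

**Further compounds**
F1 | step 9 | 1-(2,3,4,6-tetramethoxyphenyl)ethan-1-one | COc1cc(OC)c(C(C)=O)c(OC)c1OC
F2 | step 9 | 1-(2-hydroxy-3,4,6-trimethoxyphenyl)ethan-1-one | COc1cc(OC)c(C(C)=O)c(O)c1OC
F3 | step 9 | (E)-3-[2,4-bis(benzyloxy)-5-methoxyphenyl]-1-(2-hydroxy-3,4,6-trimethoxyphenyl)prop-2-en-1-one | COc1cc(/C=C/C(=O)c2c(O)c(OC)c(OC)cc2OC)c(OCc2ccccc2)cc1OCc1ccccc1
F4 | step 9 | 2-[2,4-bis(benzyloxy)-5-methoxyphenyl]-5,7,8-trimethoxy-4H-chromen-4-one | COc1cc(-c2cc(=O)c3c(OC)cc(OC)c(OC)c3o2)c(OCc2ccccc2)cc1OCc1ccccc1
F5 | step 9 | racemic 2-[2,4-bis(benzyloxy)-5-methoxyphenyl]-2,3-epoxy-5,7,8-trimethoxychroman-4-one (cis-fused epoxide, one enantiomer drawn) | COc1cc([C@]23Oc4c(OC)c(OC)cc(OC)c4C(=O)[C@H]2O3)c(OCc2ccccc2)cc1OCc1ccccc1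
F6 | step 10 | 2-(2,4-dihydroxy-5-methoxyphenyl)-3-hydroxy-5,7,8-trimethoxy-4H-chromen-4-one | COc1cc(-c2oc3c(OC)c(OC)cc(OC)c3c(=O)c2O)c(O)cc1O
F7 | step 2 | 1-(2,3,4,6-tetramethoxyphenyl)ethan-1-one | COc1cc(OC)c(C(C)=O)c(OC)c1OC
F8 | step 2 | 1-(2-hydroxy-3,4,6-trimethoxyphenyl)ethan-1-one | COc1cc(OC)c(C(C)=O)c(O)c1OC
F9 | step 2 | 2-bromo-1-(2-hydroxy-3,4,6-trimethoxyphenyl)ethan-1-one | COc1cc(OC)c(C(=O)CBr)c(O)c1OC
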